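**Plan**

- Retrosynthesis: the six phenols are unmasked last (two tosylates, then four benzyl ethers). The dihydrofuran is then cut at O1–C2 and C2–C3 in one operation, a formal [4+1] disconnection into an o-quinone methide (O1=C7a–C3a=C3: ring A plus the C3 methine with its 3,5-dioxygenated aryl group) and a one-carbon sulfonium benzylide that carries the 2,4-dioxygenated aryl group of C2.
- Enabling feature: C3a of ring A lies between two equivalent oxygens (O1 and the C4 oxygen) and para to the arylethyl chain, so lithiation there is unambiguous and either oxygen can become O1. C3 is a diaryl methine that can ionise to the quinone methide. C2 is a benzylic CH bearing only H and an aryl group, so it can come from an ylide whose sulfide is both chiral controller and leaving group.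
- Forward, ring A branch: dihydroresveratrol is formylated between its resorcinol oxygens by directed ortho-lithiation; chelation-controlled mono-debenzylation frees one ortho oxygen; Grignard addition of the C3 aryl group and sulfinate substitution give the quinone methide precursor.
- Forward, C2 branch: 2,4-dihydroxybenzaldehyde is carried as its bis-tosylate (temporary electron-withdrawing groups that keep the sulfonium salt stable and the ring closure SN2) and S-alkylates (1R,4R,5R)-isothiocineole.
- All four arenes are bought; the only ring made is the dihydrofuran, closed by O1–C2 bond formation in the annulation. C2 comes from the chiral sulfide (ylide-face control, then inversion on ring closure); C3 from the anti-selective C–C bond formation of the same step (trans).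

Key step: step 12

Assumption: ylide 18 is taken to react on the same face as in benzylidene transfer from this sulfonium type to aldehydes (aryl group turned away from the bicycle, attack away from the gem-dimethyl carbon), which maps onto 2S here; if the sense proved opposite, the enantiomeric sulfide from (S)-limonene would be used in the same way.

**Route**

Step 1
Reactants: 1 dihydroresveratrol
Product: 2 1,3-bis(methoxymethoxy)-5-{2-[4-(methoxymethoxy)phenyl]ethyl}benzene
Conditions: MOMCl (3.6 equiv), i-Pr2NEt (4.5 equiv), DMF, 0 °C → rt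
Reagents that add atoms: chloromethyl methyl ether, COCCl
Why: O-alkylation of all three phenols (MOM acetal formation) protects them and installs the directing groups for the ortho-lithiation; no stereocentre is involved.

Step 2
Reactants: 2 tris-MOM ether
Product: 4 2,6-bis(methoxymethoxy)-4-{2-[4-(methoxymethoxy)phenyl]ethyl}benzaldehyde, via aryllithium 3 (not isolated)
Conditions: n-BuLi (1.15 equiv), THF, 0 °C; DMF (3 equiv), 0 °C → rt; H2O
Reagents that add atoms: N,N-dimethylformamide, CN(C)C=O
Why: Directed ortho-metalation should occur at the ring position flanked by two MOM ethers (cooperative direction, most acidic aryl C–H), and the aryllithium is formylated by DMF.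

Step 3
Reactants: 4 tris-MOM aldehyde
Product: 5 2,6-dihydroxy-4-[2-(4-hydroxyphenyl)ethyl]benzaldehyde
Conditions: HCl (conc. aq., cat.), MeOH/THF, 50 °C
Reagents that add atoms: none
Why: Acid-catalysed acetal exchange with methanol cleaves the three MOM ethers, while the hydrogen-bonded aldehyde deactivates ring A toward reaction with the released formaldehyde equivalent.

Step 4
Reactants: 5 triol aldehyde
Product: 6 2,6-bis(benzyloxy)-4-{2-[4-(benzyloxy)phenyl]ethyl}benzaldehyde
Conditions: BnBr (3.6 equiv), K2CO3 (4 equiv), DMF, 60 °C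
Reagents that add atoms: benzyl bromide, BrCc1ccccc1
Why: Exhaustive Williamson etherification; with excess halide in DMF the two hydrogen-bonded ortho hydroxyls are alkylated as well.

Step 5
Reactants: 6 tris-benzyl aldehyde
Product: 7 2-(benzyloxy)-4-{2-[4-(benzyloxy)phenyl]ethyl}-6-hydroxybenzaldehyde
Conditions: MgBr2·OEt2 (1.5 equiv), toluene/Et2O, 80 °C; H2O
Reagents that add atoms: none
Why: Chelation-controlled Lewis-acid ether cleavage: MgBr2 bound between the aldehyde oxygen and one ortho ether oxygen activates only that benzyl group toward bromide, the resulting magnesium phenoxide–aldehyde chelate shuts off cleavage of the second ortho ether, and the remote benzyl ether is not activated.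

Step 6
Reactants: 7 mono-phenol aldehyde; 8 1,3-bis(benzyloxy)-5-bromobenzene
Product: 10 racemic 3-(benzyloxy)-2-{[3,5-bis(benzyloxy)phenyl](hydroxy)methyl}-5-{2-[4-(benzyloxy)phenyl]ethyl}phenol, via Grignard reagent 9 (not isolated)
Conditions: 8 (2.4 equiv), Mg turnings, THF, rt; then 7, THF, 0 °C → rt; H2O
Reagents that add atoms: none
Why: Grignard addition to the aldehyde after the first equivalent has deprotonated the phenol; the carbinol centre forms racemic, which does not matter because it becomes sp2 in step 12.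

Step 7
Reactants: 10 o-hydroxybenzhydrol
Product: 11 racemic 3-(benzyloxy)-2-{[3,5-bis(benzyloxy)phenyl][(4-methylphenyl)sulfonyl]methyl}-5-{2-[4-(benzyloxy)phenyl]ethyl}phenol
Conditions: p-TolSO2H (3 equiv, freshly liberated from its sodium salt), CH2Cl2, rt
Reagents that add atoms: p-toluenesulfinic acid, Cc1ccc(cc1)S(=O)O
Why: Acid-promoted ionisation of the o-hydroxybenzhydrol to the o-quinone methide/benzhydryl cation and S-alkylation of the sulfinate (SN1-type substitution) should give the bench-stable sulfone, a base-triggered o-quinone methide precursor.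

Step 8
Reactants: 12 2,4-dihydroxybenzaldehyde
Product: 13 4-formylbenzene-1,3-diyl bis(4-methylbenzenesulfonate)
Conditions: TsCl (2.3 equiv), Et3N (3 equiv), DMAP (cat.), CH2Cl2, 0 °C → rt
Reagents that add atoms: p-toluenesulfonyl chloride, Cc1ccc(cc1)S(=O)(=O)Cl
Why: O-sulfonylation of both phenols installs base-tolerant, electron-withdrawing protecting groups for the ylide chemistry.

Step 9
Reactants: 13 bis-tosyloxy aldehyde
Product: 14 4-(hydroxymethyl)benzene-1,3-diyl bis(4-methylbenzenesulfonate)
Conditions: NaBH4, THF/MeOH, 0 °C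
Reagents that add atoms: none
Why: Hydride reduction of the aldehyde; aryl sulfonates are inert to NaBH4 at 0 °C.

Step 10
Reactants: 14 benzylic alcohol
Product: 15 4-(bromomethyl)benzene-1,3-diyl bis(4-methylbenzenesulfonate)
Conditions: PBr3 (0.4 equiv), CH2Cl2, 0 °C
Reagents that add atoms: phosphorus tribromide, BrP(Br)Br
Why: Bromination of a primary benzylic alcohol through its phosphite (SN2); the electron-poor ring suppresses ionisation and self-alkylation.

Step 11
Reactants: 15 benzylic bromide; 16 (1R,4R,5R)-isothiocineole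
Product: 17 (1R,4R,5R)-6-{2,4-bis[(4-methylphenyl)sulfonyloxy]benzyl}-4,7,7-trimethyl-6-thiabicyclo[3.2.1]octan-6-ium trifluoromethanesulfonate (benzyl group on the exo face of sulfur)
Conditions: 16 (1.1 equiv), LiOSO2CF3 (5 equiv), CH2Cl2/H2O, rt
Reagents that add atoms: lithium trifluoromethanesulfonate, [Li+].[O-]S(=O)(=O)C(F)(F)F
Why: SN2 S-alkylation of the sulfide on its less hindered exo lone pair should give one sulfonium diastereomer, and exchange of bromide for triflate in the two-phase system prevents dealkylation.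

Step 12
Reactants: 11 sulfone; 17 sulfonium triflate
Product: 21 4-[(2S,3S)-4-(benzyloxy)-3-[3,5-bis(benzyloxy)phenyl]-6-{2-[4-(benzyloxy)phenyl]ethyl}-2,3-dihydro-1-benzofuran-2-yl]benzene-1,3-diyl bis(4-methylbenzenesulfonate), via sulfonium ylide 18 (not isolated), via o-quinone methide 19 (not isolated), via betaine 20 (not isolated)
Conditions: 17 (1.3 equiv), Cs2CO3 (3.5 equiv), MeCN/CH2Cl2, −20 °C → rt
Reagents that add atoms: none
Why: Proposed new method: Cs2CO3 converts 11 into o-quinone methide 19 (phenoxide formation, E1cB loss of sulfinate) and 17 into ylide 18, whose carbon adds to the exocyclic carbon of 19 with rearomatisation of ring A to give betaine 20, and the ring-A phenoxide then displaces the sulfide at C2, forming the O1–C2 bond and closing the dihydrofuran. The closest known reactions are the racemic formal [4+1] annulation of base-generated o-quinone methides from 2-(1-sulfonylalkyl)phenols with carbonyl-stabilised sulfonium ylides and the asymmetric benzylidene transfer from isothiocineole-derived sulfonium salts to aldehydes, imines and Michael acceptors; the new element is a chiral semi-stabilised benzylide on an o-quinone methide. The ring closure is a 5-exo-tet SN2 displacement with inversion at C2. C2 is controlled by the sulfide (a single ylide conformer reacts on the face away from the gem-dimethyl carbon to give the 2R betaine, and inversion gives 2S), while C3 follows from the relative topicity of the addition, in which the two aryl groups avoid each other as in the known trans-selective sulfonium-ylide annulations of o-quinone methides, giving 3S and the trans product; any cis isomer would have the same C2 configuration and be removed by chromatography. The step needs C-attack of the ylide to outrun O-benzylation of the phenoxide by 17 and an SN2 rather than SN1 closure; both are secured by the two tosyloxy groups, which acidify the benzylic CH2 and destabilise the 2,4-dioxygenated benzylic cation, while the flanking benzyl ether and diarylmethyl group shield the phenoxide oxygen from intermolecular alkylation.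

Step 13
Reactants: 21 bis-tosylate
Product: 22 4-[(2S,3S)-4-(benzyloxy)-3-[3,5-bis(benzyloxy)phenyl]-6-{2-[4-(benzyloxy)phenyl]ethyl}-2,3-dihydro-1-benzofuran-2-yl]benzene-1,3-diol
Conditions: Mg turnings (20 equiv), MeOH/THF, rt; aq. NH4Cl
Reagents that add atoms: none
Why: Reductive desulfonylation: electron transfer from Mg to the arenesulfonates cleaves the S–O bonds at room temperature without hot alkali, so the benzyl ethers and both stereocentres should be untouched.

Step 14
Reactants: 22 tetrabenzyl ether
Product: 23 4-[(2S,3S)-3-(3,5-dihydroxyphenyl)-4-hydroxy-6-[2-(4-hydroxyphenyl)ethyl]-2,3-dihydro-1-benzofuran-2-yl]benzene-1,3-diol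
Conditions: H2 (1 atm), Pd/C (10 wt%), EtOAc/MeOH, rt
Reagents that add atoms: none
Why: Catalytic hydrogenolysis of the four O-benzyl ethers under neutral conditions; the cyclic benzylic C2–O1 ether is expected to be cleaved much more slowly than acyclic O-benzyl groups, and neither stereocentre is affected.

**Compound list**

1 | dihydroresveratrol, 5-[2-(4-hydroxyphenyl)ethyl]benzene-1,3-diol | Oc1ccc(CCc2cc(O)cc(O)c2)cc1 | starting material
2 | 1,3-bis(methoxymethoxy)-5-{2-[4-(methoxymethoxy)phenyl]ethyl}benzene | COCOc1ccc(CCc2cc(OCOC)cc(OCOC)c2)cc1 | intermediate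
3 | {2,6-bis(methoxymethoxy)-4-{2-[4-(methoxymethoxy)phenyl]ethyl}phenyl}lithium | [Li]c1c(OCOC)cc(CCc2ccc(OCOC)cc2)cc1OCOC | intermediate (not isolated)
4 | 2,6-bis(methoxymethoxy)-4-{2-[4-(methoxymethoxy)phenyl]ethyl}benzaldehyde | COCOc1ccc(CCc2cc(OCOC)c(C=O)c(OCOC)c2)cc1 | intermediate
5 | 2,6-dihydroxy-4-[2-(4-hydroxyphenyl)ethyl]benzaldehyde | O=Cc1c(O)cc(CCc2ccc(O)cc2)cc1O | intermediate
6 | 2,6-bis(benzyloxy)-4-{2-[4-(benzyloxy)phenyl]ethyl}benzaldehyde | O=Cc1c(OCc2ccccc2)cc(CCc2ccc(OCc3ccccc3)cc2)cc1OCc1ccccc1 | intermediate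
7 | 2-(benzyloxy)-4-{2-[4-(benzyloxy)phenyl]ethyl}-6-hydroxybenzaldehyde | O=Cc1c(O)cc(CCc2ccc(OCc3ccccc3)cc2)cc1OCc1ccccc1 | intermediate
8 | 1,3-bis(benzyloxy)-5-bromobenzene | Brc1cc(OCc2ccccc2)cc(OCc2ccccc2)c1 | starting material
9 | [3,5-bis(benzyloxy)phenyl]magnesium bromide | Br[Mg]c1cc(OCc2ccccc2)cc(OCc2ccccc2)c1 | intermediate (not isolated)
10 | racemic 3-(benzyloxy)-2-{[3,5-bis(benzyloxy)phenyl](hydroxy)methyl}-5-{2-[4-(benzyloxy)phenyl]ethyl}phenol | OC(c1cc(OCc2ccccc2)cc(OCc2ccccc2)c1)c1c(O)cc(CCc2ccc(OCc3ccccc3)cc2)cc1OCc1ccccc1 | intermediate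
11 | racemic 3-(benzyloxy)-2-{[3,5-bis(benzyloxy)phenyl][(4-methylphenyl)sulfonyl]methyl}-5-{2-[4-(benzyloxy)phenyl]ethyl}phenol | Cc1ccc(cc1)S(=O)(=O)C(c1cc(OCc2ccccc2)cc(OCc2ccccc2)c1)c1c(O)cc(CCc2ccc(OCc3ccccc3)cc2)cc1OCc1ccccc1 | intermediate
12 | 2,4-dihydroxybenzaldehyde | O=Cc1ccc(O)cc1O | starting material
13 | 4-formylbenzene-1,3-diyl bis(4-methylbenzenesulfonate) | O=Cc1ccc(OS(=O)(=O)c2ccc(C)cc2)cc1OS(=O)(=O)c1ccc(C)cc1 | intermediate
14 | 4-(hydroxymethyl)benzene-1,3-diyl bis(4-methylbenzenesulfonate) | OCc1ccc(OS(=O)(=O)c2ccc(C)cc2)cc1OS(=O)(=O)c1ccc(C)cc1 | intermediate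
15 | 4-(bromomethyl)benzene-1,3-diyl bis(4-methylbenzenesulfonate) | BrCc1ccc(OS(=O)(=O)c2ccc(C)cc2)cc1OS(=O)(=O)c1ccc(C)cc1 | intermediate
16 | (1R,4R,5R)-4,7,7-trimethyl-6-thiabicyclo[3.2.1]octane (isothiocineole) | C[C@@H]1CC[C@@H]2C[C@H]1SC2(C)C | starting material
17 | (1R,4R,5R)-6-{2,4-bis[(4-methylphenyl)sulfonyloxy]benzyl}-4,7,7-trimethyl-6-thiabicyclo[3.2.1]octan-6-ium trifluoromethanesulfonate, exo S-benzyl | C[C@@H]1CC[C@@H]2C[C@H]1[S@@+](Cc1ccc(OS(=O)(=O)c3ccc(C)cc3)cc1OS(=O)(=O)c1ccc(C)cc1)C2(C)C.[O-]S(=O)(=O)C(F)(F)F | intermediate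
18 | sulfonium benzylide derived from 17 | C[C@@H]1CC[C@@H]2C[C@H]1[S@@+]([CH-]c1ccc(OS(=O)(=O)c3ccc(C)cc3)cc1OS(=O)(=O)c1ccc(C)cc1)C2(C)C | intermediate (not isolated)
19 | 5-(benzyloxy)-6-{[3,5-bis(benzyloxy)phenyl]methylidene}-3-{2-[4-(benzyloxy)phenyl]ethyl}cyclohexa-2,4-dien-1-one (alkene geometry not defined) | O=C1C=C(CCc2ccc(OCc3ccccc3)cc2)C=C(OCc2ccccc2)C1=Cc1cc(OCc2ccccc2)cc(OCc2ccccc2)c1 | intermediate (not isolated)
20 | betaine: 3-(benzyloxy)-2-{(1S,2R)-1-[3,5-bis(benzyloxy)phenyl]-2-{2,4-bis[(4-methylphenyl)sulfonyloxy]phenyl}-2-[(1R,4R,5R)-4,7,7-trimethyl-6-thiabicyclo[3.2.1]octan-6-ium-6-yl]ethyl}-5-{2-[4-(benzyloxy)phenyl]ethyl}phenolate | C[C@@H]1CC[C@@H]2C[C@H]1[S@@+]([C@@H](c1ccc(OS(=O)(=O)c3ccc(C)cc3)cc1OS(=O)(=O)c1ccc(C)cc1)[C@@H](c1cc(OCc3ccccc3)cc(OCc3ccccc3)c1)c1c([O-])cc(CCc3ccc(OCc4ccccc4)cc3)cc1OCc1ccccc1)C2(C)C | intermediate (not isolated)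
21 | 4-[(2S,3S)-4-(benzyloxy)-3-[3,5-bis(benzyloxy)phenyl]-6-{2-[4-(benzyloxy)phenyl]ethyl}-2,3-dihydro-1-benzofuran-2-yl]benzene-1,3-diyl bis(4-methylbenzenesulfonate) | C(c1ccccc1)Oc1ccc(CCc2cc(OCc4ccccc4)c3c(c2)O[C@H](c2ccc(OS(=O)(=O)c4ccc(C)cc4)cc2OS(=O)(=O)c2ccc(C)cc2)[C@H]3c2cc(OCc4ccccc4)cc(OCc4ccccc4)c2)cc1 | intermediate
22 | 4-[(2S,3S)-4-(benzyloxy)-3-[3,5-bis(benzyloxy)phenyl]-6-{2-[4-(benzyloxy)phenyl]ethyl}-2,3-dihydro-1-benzofuran-2-yl]benzene-1,3-diol | C(c1ccccc1)Oc1ccc(CCc2cc(OCc4ccccc4)c3c(c2)O[C@H](c2ccc(O)cc2O)[C@H]3c2cc(OCc4ccccc4)cc(OCc4ccccc4)c2)cc1 | intermediate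
23 | 4-[(2S,3S)-3-(3,5-dihydroxyphenyl)-4-hydroxy-6-[2-(4-hydroxyphenyl)ethyl]-2,3-dihydro-1-benzofuran-2-yl]benzene-1,3-diol | Oc1ccc(CCc2cc(O)c3c(c2)O[C@H](c2ccc(O)cc2O)[C@H]3c2cc(O)cc(O)c2)cc1 | target

**Step count**

Total: 14 steps. Longest linear sequence: 10 steps (steps 1–7, 12, 13, 14, from dihydroresveratrol); the sulfonium branch is 4 steps (steps 8–11).

**Steps most likely to fail**

Step 12. What may go wrong: poor facial discrimination in the C–C bond-forming addition of 18 to 19 (low enantiomeric purity or a cis/trans mixture), or O-benzylation of the phenoxide of 11 by 17 outrunning ylide formation. Fallback with known chemistry, setting out from 11 and 15 and returning at 21: bromide 15 is quaternised with tetrahydrothiophene in acetone to give the achiral salt 1-{2,4-bis[(4-methylphenyl)sulfonyloxy]benzyl}thiolan-1-ium bromide F1. With 11 and Cs2CO3 in MeCN/CH2Cl2, F1 is used in the established racemic sulfonium-ylide [4+1] annulation of base-generated o-quinone methides, which should give 21 as the racemate, that is together with its mirror image, the (2R,3R)-dihydrobenzofuran F2. The enantiomers are separated by preparative chromatography on a chiral stationary phase, and 21 is carried on.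

Step 14. What may go wrong: hydrogenolysis of the doubly activated benzylic C2–O1 bond once the C2 aryl group is an electron-rich resorcinol, leading to ring opening. Fallback, setting out from 21 and returning at 23: the order of the last two operations is reversed, so that the electron-withdrawing tosyloxy groups still deactivate the C2–O1 bond during hydrogenolysis. 21 is hydrogenolysed (H2, Pd/C, EtOAc/MeOH) to the tetraphenol bis-tosylate F5, and the two sulfonates are then removed with Mg in MeOH/THF as in step 13 to give 23.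

Step 7. What may go wrong: capture of the ionised benzhydryl cation by the electron-rich 3,5-bis(benzyloxy)phenyl ring of a second molecule (Friedel–Crafts oligomerisation) in competition with sulfinate. Fallback, setting out from 7 and returning at 21: the o-quinone methide is generated without acid. 7 is converted with Boc2O, i-Pr2NEt and DMAP (cat.) in CH2Cl2 into the aryl tert-butyl carbonate F3. Grignard reagent 9 is added to F3 in THF at −78 °C; the resulting alkoxide takes over the Boc group from the neighbouring phenol oxygen to give the bromomagnesium phenoxide of the benzylic tert-butyl carbonate F4 (not isolated). On warming, F4 loses tert-butyl carbonate to give 19 in the presence of ylide 18, preformed from 17 with LiN(SiMe3)2 in THF at −78 °C, and the annulation of step 12 then gives 21.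

**Further compounds**

F1 | step 12 | 1-{2,4-bis[(4-methylphenyl)sulfonyloxy]benzyl}thiolan-1-ium bromide | [Br-].C1CC[S+](C1)Cc1ccc(OS(=O)(=O)c2ccc(C)cc2)cc1OS(=O)(=O)c1ccc(C)cc1
F2 | step 12 | 4-[(2R,3R)-4-(benzyloxy)-3-[3,5-bis(benzyloxy)phenyl]-6-{2-[4-(benzyloxy)phenyl]ethyl}-2,3-dihydro-1-benzofuran-2-yl]benzene-1,3-diyl bis(4-methylbenzenesulfonate) | C(c1ccccc1)Oc1ccc(CCc2cc(OCc4ccccc4)c3c(c2)O[C@@H](c2ccc(OS(=O)(=O)c4ccc(C)cc4)cc2OS(=O)(=O)c2ccc(C)cc2)[C@@H]3c2cc(OCc4ccccc4)cc(OCc4ccccc4)c2)cc1
F3 | step 7 | 3-(benzyloxy)-5-{2-[4-(benzyloxy)phenyl]ethyl}-2-formylphenyl tert-butyl carbonate | O=Cc1c(OC(=O)OC(C)(C)C)cc(CCc2ccc(OCc3ccccc3)cc2)cc1OCc1ccccc1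
F4 | step 7 | bromomagnesium 3-(benzyloxy)-2-{[3,5-bis(benzyloxy)phenyl][(tert-butoxycarbonyl)oxy]methyl}-5-{2-[4-(benzyloxy)phenyl]ethyl}phenoxide | CC(C)(C)OC(=O)OC(c1cc(OCc2ccccc2)cc(OCc2ccccc2)c1)c1c(O[Mg]Br)cc(CCc2ccc(OCc3ccccc3)cc2)cc1OCc1ccccc1
F5 | step 14 | 4-[(2S,3S)-3-(3,5-dihydroxyphenyl)-4-hydroxy-6-[2-(4-hydroxyphenyl)ethyl]-2,3-dihydro-1-benzofuran-2-yl]benzene-1,3-diyl bis(4-methylbenzenesulfonate) | Oc1ccc(CCc2cc(O)c3c(c2)O[C@H](c2ccc(OS(=O)(=O)c4ccc(C)cc4)cc2OS(=O)(=O)c2ccc(C)cc2)[C@H]3c2cc(O)cc(O)c2)cc1
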